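## Retrosynthetic overview

1. Target ⇒ C-2 acetylation and C-17 equilibration, γ-lactone closure, chelation-controlled reduction of C-7 and C-2, and α-chlorination at C-6 of the ten-membered 2,7-diketone 30.
2. 30 ⇒ ozonolysis of the C-2=C-7 ring-fusion olefin left by Birch reduction of the anisole ring of tricycle 23. The arene of a hydrophenanthrene is the latent ten-membered ring.
3. 23 ⇒ α-face oxygenation of a trans-fused tricycle: OsO4 at C-8/C-9, singlet-oxygen ene at C-12, reductive Rubottom at C-10/C-11; the C-17 to C-19 unit comes from a Reformatsky reaction on the C-8 benzylic ketone.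
4. Tricyclic enone 11 ⇒ enantioselective Robinson annulation of 6-methoxy-1-methyl-2-tetralone (two steps from 6-methoxy-1-tetralone) with ethyl vinyl ketone.
5. Ring order: rings C and B are bought, ring A is formed in step 3, the ten-membered ring in step 14 (from rings B and C), the lactone in step 16.

Assumption: atoms carry briarane-type labels C-1 to C-20 (C-15 = methyl on C-1, C-16 = exocyclic methylene carbon, C-18 = methyl on C-17, C-19 = lactone carbonyl, C-20 = methyl on C-11); "α" is the face opposite the C-15 methyl; C-17 is carried as a roughly 1:1 mixture from step 7 until step 17. The route is a plan; no step has been run.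

## Route

Step 1
Reactants: 1 6-methoxy-1-tetralone
Product: 3 7-methoxy-4-methyl-1,2-dihydronaphthalene, via tertiary benzylic alcohol 2 (not isolated)
Conditions: MeMgBr, THF, 0 °C → rt; aq. HCl; TsOH·H2O (cat.), toluene, 80 °C
Reagents that add atoms: methylmagnesium bromide, C[Mg]Br
Why: Grignard addition to the aryl ketone followed by acid-catalysed E1 dehydration of the tertiary benzylic alcohol (cation stabilised by the para methoxy group) gives the trisubstituted styrene; no stereocentre is formed.

Step 2
Reactants: 3 7-methoxy-4-methyl-1,2-dihydronaphthalene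
Product: 5 6-methoxy-1-methyl-2-tetralone (racemic), via epoxide 4 (not isolated)
Conditions: mCPBA, NaHCO3, CH2Cl2, 0 °C; then BF3·OEt2 (cat.), −20 °C
Reagents that add atoms: meta-chloroperoxybenzoic acid, O=C(OO)c1cccc(Cl)c1
Why: Prilezhaev epoxidation of the electron-rich styrene and Lewis-acid Meinwald rearrangement (opening to the para-methoxybenzylic tertiary cation, 1,2-hydride shift) give the 2-tetralone, whose C-1 centre is racemic but is erased in the enamine of step 3.

Step 3
Reactants: 5 6-methoxy-1-methyl-2-tetralone; 6 (R)-1-phenylethylamine; 7 ethyl vinyl ketone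
Product: 11 tricyclic enone, via imine 8 (not isolated), via Michael adduct imine 9 (not isolated), via diketone 10 (not isolated)
Conditions: 6, TsOH·H2O (cat.), toluene, reflux (Dean–Stark); 7, THF, 40 °C; aq. AcOH, rt; NaOMe, MeOH, 60 °C
Reagents that add atoms: none
Why: Robinson annulation in its chiral-imine (deracemising Michael) form: the conjugated secondary enamine tautomer of 8 adds to the enone through a compact aza-ene-like transition state on the face away from the phenyl group of the auxiliary, which sets the quaternary C-1 centre (R in 10, the sense taken by analogy with the 2-methylcyclohexanone case), and methoxide-mediated intramolecular aldol condensation closes ring A.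

Step 4
Reactants: 11 tricyclic enone
Product: 14 α-silyloxy ketone, via lithium enolate 12 (not isolated), via silyl enol ether 13 (not isolated)
Conditions: Li, NH3/THF, t-BuOH (1 equiv), −78 °C; isoprene; Me3SiCl, Et3N, THF, 0 °C; mCPBA, NaHCO3, CH2Cl2, −20 °C
Reagents that add atoms: chlorotrimethylsilane, C[Si](C)(C)Cl; meta-chloroperoxybenzoic acid, O=C(OO)c1cccc(Cl)c1
Why: dissolving-metal conjugate reduction protonates C-10 axially to give the trans ring fusion (H-10 α), the regiodefined enolate is silylated, and Rubottom oxidation delivers oxygen to C-11 from the α face, anti to the axial C-15 methyl, so that C-11 carries OSiMe3 α and CH3 β.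

Step 5
Reactants: 14 α-silyloxy ketone
Product: 15 vinyl triflate
Conditions: KN(SiMe3)2, THF, −78 °C; PhNTf2, −78 → 0 °C; aq. NH4Cl
Reagents that add atoms: N-phenylbis(trifluoromethanesulfonimide), O=S(=O)(N(c1ccccc1)S(=O)(=O)C(F)(F)F)C(F)(F)F
Why: C-11 is quaternary, so the ketone can be deprotonated only at C-13 and O-triflation of the potassium enolate gives a single vinyl triflate, which masks the later C-12/C-13 olefin against the oxidants of steps 6 and 8.

Step 6
Reactants: 15 vinyl triflate
Product: 16 benzylic ketone
Conditions: CrO3, AcOH/H2O (9:1), rt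
Reagents that add atoms: chromium trioxide, O=[Cr](=O)=O
Why: benzylic C–H oxidation by hexavalent chromium at the only benzylic methylene (C-8; the other benzylic carbon, C-1, is quaternary), with the electron-poor vinyl triflate inert and the labile tertiary trimethylsilyl ether hydrolysed in the aqueous acid.

Step 7
Reactants: 16 benzylic ketone; 17 methyl 2-bromopropanoate
Product: 19 styrenyl ester, via β-hydroxy ester 18 (not isolated)
Conditions: Zn, THF, reflux; aq. NH4Cl; TsOH·H2O (cat.), benzene, 50 °C
Reagents that add atoms: none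
Why: Reformatsky addition of the zinc enolate to the aryl ketone (the free tertiary hydroxyl only consumes one equivalent of reagent) and acid-catalysed E1 dehydration of the tertiary benzylic carbinol to the endocyclic, arene-conjugated olefin (the exocyclic isomer suffers peri strain); C-17 is formed as a mixture that is corrected in step 17.

Step 8
Reactants: 19 styrenyl ester
Product: 20 8α,9α-diol
Conditions: OsO4 (cat.), N-methylmorpholine N-oxide, citric acid, t-BuOH/H2O, rt
Reagents that add atoms: N-methylmorpholine N-oxide, C[N+]1([O-])CCOCC1; water, O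
Why: Upjohn syn-dihydroxylation of the trisubstituted styrene from the α face, because the β face is screened by the axial C-15 and C-20 methyl groups, sets C-8 (OH α, side chain β) and C-9 (OH α) in one event, and the electron-poor vinyl triflate does not react.

Step 9
Reactants: 20 8α,9α-diol
Product: 21 C-12/C-13 olefin
Conditions: Pd(OAc)2 (cat.), PPh3, HCO2H, Et3N, DMF, 60 °C
Reagents that add atoms: none
Why: palladium-catalysed formate reduction of the vinyl triflate (oxidative addition of zerovalent palladium, decarboxylation of the formate ligand to a hydride, reductive elimination) unmasks the olefin without touching the diol, the ester or the arene.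

Step 10
Reactants: 21 C-12/C-13 olefin
Product: 23 tetraol ester, via allylic hydroperoxide 22 (not isolated)
Conditions: O2, hν (visible), tetraphenylporphyrin (cat.), CH2Cl2, 0 °C; PPh3, rt
Reagents that add atoms: oxygen, O=O
Why: Schenck ene reaction of singlet oxygen, in which C-14 is the only carbon with abstractable allylic hydrogen (C-11 is quaternary), so oxygen is delivered to C-12 with shift of the double bond to C-13/C-14, suprafacially on the α face that is favoured both by the directing α hydroxyl at C-11 and by the axial α hydrogen at C-14, and phosphine reduction of the hydroperoxide gives the 12α alcohol.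

Step 11
Reactants: 23 tetraol ester
Product: 26 dienol ether tetraol ester, via lithium carboxylate 24 (not isolated), via dihydroanisole carboxylate 25 (not isolated)
Conditions: LiOH·H2O, THF/MeOH/H2O, rt; Li, NH3/THF/t-BuOH, −78 → −33 °C; NH4Cl; MeI, NaHCO3, DMF, rt
Reagents that add atoms: lithium hydroxide, [Li+].[OH-]; iodomethane, CI
Why: Birch reduction of the anisole ring with all hydroxyls present as lithium alkoxides (which protects the benzylic C-8–O bond from hydrogenolysis and leaves the isolated olefin alone) and the ester masked as its inert carboxylate; the usual anisole regiochemistry puts the new sp3 centres at the unsubstituted C-3 and C-6, leaving the enol ether and the tetrasubstituted C-2=C-7 olefin, and O-alkylation of the carboxylate restores the methyl ester.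

Step 12
Reactants: 26 dienol ether tetraol ester
Product: 28 β,γ-unsaturated ketone diacetate, via diacetate dienol ether 27 (not isolated)
Conditions: Ac2O, pyridine, DMAP (cat.), CH2Cl2, rt; oxalic acid, THF/H2O, 0 °C
Reagents that add atoms: acetic anhydride, CC(=O)OC(C)=O; water, O
Why: DMAP-catalysed acetylation esterifies only the two secondary alcohols (C-9 and C-12), the tertiary ones being inert at room temperature, and dilute oxalic acid hydrolyses the enol ether to the β,γ-unsaturated C-5 ketone without moving the olefin into conjugation.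

Step 13
Reactants: 28 β,γ-unsaturated ketone diacetate
Product: 29 methylene diene
Conditions: Zn, CH2Br2, TiCl4, THF/CH2Cl2, 0 °C → rt
Reagents that add atoms: dibromomethane, BrCBr
Why: Lombardo–Takai methylenation with the non-basic zinc/titanium methylene reagent converts the enolisable β,γ-unsaturated ketone to the exocyclic methylene without isomerisation and tolerates esters and free hydroxyls.

Step 14
Reactants: 29 methylene diene
Product: 30 ten-membered 2,7-diketone
Conditions: O3, NaHCO3, CH2Cl2/MeOH, −78 °C (Sudan Red 7B end point); Me2S, −78 °C → rt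
Reagents that add atoms: ozone, [O-][O+]=O
Why: Criegee ozonolysis with dye-indicated stoichiometry, in which electrophilic ozone reacts fastest with the tetrasubstituted ring-fusion olefin (faster than the 1,1-disubstituted methylene and the acetoxy-deactivated, hindered C-13=C-14 olefin), so that the former aromatic ring and ring B become the ten-membered ring.

Step 15
Reactants: 30 ten-membered 2,7-diketone
Product: 31 (6S)-6-chloro diketone
Conditions: LiN(SiMe3)2 (1.1 equiv), THF, −78 → −40 °C; N-chlorosuccinimide, −78 °C; AcOH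
Reagents that add atoms: N-chlorosuccinimide, O=C1CCC(=O)N1Cl
Why: enolate α-chlorination: the C-7 ketone can enolise only toward C-6 (C-8 is quaternary) and H-6 is the most acidic C–H (α to the ketone and allylic), so the equilibrated lithium dienolate forms there and is chlorinated at its α carbon; with the ring-cis dienolate held by A(1,3) strain (8-O in plane) the reagent should enter on the face opposite the C-9 limb of the ring, which gives 6S.

Step 16
Reactants: 31 (6S)-6-chloro diketone
Product: 33 hydroxy lactone, via diol ester 32 (not isolated)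
Conditions: Zn(BH4)2, Et2O, −20 → 0 °C; aq. NH4Cl; PPTS (cat.), CH2Cl2, rt
Reagents that add atoms: none
Why: chelation-controlled hydride reduction: zinc bridges the C-7 carbonyl, the 8-hydroxyl and the chlorine, the macrocycle (C-5 and C-9) then lies on one face and hydride enters from the side-chain face to give 7R; the hindered C-2 ketone is reduced in the Felkin–Anh sense (C-10 antiperiplanar, hydride passing the C-15 methyl) to give 2R, and the C-7 alkoxide closes the γ-lactone on the methyl ester (C-9 is blocked as its acetate).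

Step 17
Reactants: 33 hydroxy lactone
Product: 35 CNP0259091.2, via equilibrated hydroxy lactone 34 (not isolated)
Conditions: DBU, CH2Cl2, rt; then Ac2O, DMAP (cat.), 0 °C → rt
Reagents that add atoms: acetic anhydride, CC(=O)OC(C)=O
Why: base-mediated epimerisation through the lactone enolate equilibrates C-17 to the epimer expected to be more stable, with the methyl group on the convex face, cis to the 8-hydroxyl and away from C-9 (17R), and acetylation of the one remaining secondary alcohol (C-2) completes the target, the two tertiary alcohols being left free.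

## Compound list

1 | 6-methoxy-1-tetralone (6-methoxy-3,4-dihydronaphthalen-1(2H)-one) | COc1ccc2c(c1)CCCC2=O | starting material
2 | 6-methoxy-1-methyl-1,2,3,4-tetrahydronaphthalen-1-ol (racemic; bromomagnesium alkoxide before the quench) | COc1ccc2c(c1)CCCC2(C)O | intermediate (not isolated)
3 | 7-methoxy-4-methyl-1,2-dihydronaphthalene | COc1ccc2c(c1)CCC=C2C | intermediate
4 | 7-methoxy-4-methyl-1,2-dihydronaphthalene 3,4-oxide (racemic) | COc1ccc2c(c1)CCC1OC21C | intermediate (not isolated)
5 | 6-methoxy-1-methyl-3,4-dihydronaphthalen-2(1H)-one (racemic) | COc1ccc2c(c1)CCC(=O)C2C | intermediate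
6 | (R)-1-phenylethylamine | C[C@@H](N)c1ccccc1 | starting material
7 | ethyl vinyl ketone (pent-1-en-3-one) | C=CC(=O)CC | starting material
8 | N-[(R)-1-phenylethyl] imine of 5 (in equilibrium with its conjugated secondary enamine) | COc1ccc2c(c1)CCC(=N[C@H](C)c1ccccc1)C2C | intermediate (not isolated)
9 | N-[(R)-1-phenylethyl] imine of (R)-6-methoxy-1-methyl-1-(3-oxopentyl)-2-tetralone | COc1ccc2c(c1)CCC(=N[C@H](C)c1ccccc1)[C@]2(C)CCC(=O)CC | intermediate (not isolated)
10 | (R)-6-methoxy-1-methyl-1-(3-oxopentyl)-3,4-dihydronaphthalen-2(1H)-one | COc1ccc2c(c1)CCC(=O)[C@]2(C)CCC(=O)CC | intermediate (not isolated)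
11 | (4aS)-7-methoxy-1,4a-dimethyl-4,4a,9,10-tetrahydrophenanthren-2(3H)-one (C-12 ketone, C-10=C-11 olefin) | COc1ccc2c(c1)CCC1=C(C)C(=O)CC[C@]21C | intermediate
12 | lithium C-11/C-12 enolate of the trans-fused ketone (H-10 α) | COc1ccc2c(c1)CC[C@@H]3[C@]2(C)CCC([O-])=C3C.[Li+] | intermediate (not isolated)
13 | C-12 trimethylsilyl enol ether (C-11=C-12), H-10 α | COc1ccc2c(c1)CC[C@@H]3[C@]2(C)CCC(O[Si](C)(C)C)=C3C | intermediate (not isolated)
14 | trans-fused tricyclic C-12 ketone with 11α-trimethylsilyloxy and 11β-methyl, H-10 α | COc1ccc2c(c1)CC[C@@H]3[C@]2(C)CCC(=O)[C@@]3(C)O[Si](C)(C)C | intermediate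
15 | C-12 vinyl triflate (C-12=C-13) of 14 | COc1ccc2c(c1)CC[C@@H]3[C@]2(C)CC=C(OS(=O)(=O)C(F)(F)F)[C@@]3(C)O[Si](C)(C)C | intermediate
16 | C-8 aryl ketone with free 11α-hydroxyl and C-12 vinyl triflate | COc1ccc2c(c1)C(=O)C[C@@H]3[C@]2(C)CC=C(OS(=O)(=O)C(F)(F)F)[C@@]3(C)O | intermediate
17 | methyl 2-bromopropanoate (racemic) | CC(Br)C(=O)OC | starting material
18 | C-8 tertiary carbinol bearing the methyl propanoate side chain (mixture at C-8 and C-17) | COc1ccc2c(c1)C(O)(C(C)C(=O)OC)C[C@@H]3[C@]2(C)CC=C(OS(=O)(=O)C(F)(F)F)[C@@]3(C)O | intermediate (not isolated)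
19 | methyl 2-(tricyclic C-8=C-9 en-8-yl)propanoate, 11α-OH, C-12 vinyl triflate (C-17 mixture) | COc1ccc2c(c1)C(C(C)C(=O)OC)=C[C@@H]3[C@]2(C)CC=C(OS(=O)(=O)C(F)(F)F)[C@@]3(C)O | intermediate
20 | 8α,9α-diol (side chain 8β), 11α-OH, C-12 vinyl triflate (C-17 mixture) | COc1ccc2c(c1)[C@@](O)(C(C)C(=O)OC)[C@H](O)[C@@H]3[C@]2(C)CC=C(OS(=O)(=O)C(F)(F)F)[C@@]3(C)O | intermediate
21 | 8α,9α,11α-triol ester with C-12=C-13 olefin (C-17 mixture) | COc1ccc2c(c1)[C@@](O)(C(C)C(=O)OC)[C@H](O)[C@@H]3[C@]2(C)CC=C[C@@]3(C)O | intermediate
22 | 12α-hydroperoxide with C-13=C-14 olefin (C-17 mixture) | COc1ccc2c(c1)[C@@](O)(C(C)C(=O)OC)[C@H](O)[C@@H]3[C@]2(C)C=C[C@@H](OO)[C@@]3(C)O | intermediate (not isolated)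
23 | 8α,9α,11α,12α-tetraol methyl ester, C-13=C-14 olefin, anisole ring intact (C-17 mixture) | COc1ccc2c(c1)[C@@](O)(C(C)C(=O)OC)[C@H](O)[C@@H]3[C@]2(C)C=C[C@@H](O)[C@@]3(C)O | intermediate
24 | lithium carboxylate of 23 | COc1ccc2c(c1)[C@@](O)(C(C)C(=O)[O-])[C@H](O)[C@@H]3[C@]2(C)C=C[C@@H](O)[C@@]3(C)O.[Li+] | intermediate (not isolated)
25 | Birch product: lithium carboxylate with C-4=C-5 methyl enol ether and C-2=C-7 olefin | COC1=CCC2=C(C1)[C@@](O)(C(C)C(=O)[O-])[C@H](O)[C@@H]3[C@]2(C)C=C[C@@H](O)[C@@]3(C)O.[Li+] | intermediate (not isolated)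
26 | dienol ether tetraol methyl ester (C-4=C-5 enol ether, C-2=C-7 and C-13=C-14 olefins; C-17 mixture) | COC1=CCC2=C(C1)[C@@](O)(C(C)C(=O)OC)[C@H](O)[C@@H]3[C@]2(C)C=C[C@@H](O)[C@@]3(C)O | intermediate
27 | 9α,12α-diacetate of 26 | COC1=CCC2=C(C1)[C@@](O)(C(C)C(=O)OC)[C@H](OC(C)=O)[C@@H]3[C@]2(C)C=C[C@@H](OC(C)=O)[C@@]3(C)O | intermediate (not isolated)
28 | C-5 ketone with C-2=C-7 olefin (β,γ-unsaturated), 9α,12α-diacetate, 8α,11α-diol, methyl ester (C-17 mixture) | O=C1CCC2=C(C1)[C@@](O)(C(C)C(=O)OC)[C@H](OC(C)=O)[C@@H]3[C@]2(C)C=C[C@@H](OC(C)=O)[C@@]3(C)O | intermediate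
29 | C-5 exocyclic methylene analogue of 28 | C=C1CCC2=C(C1)[C@@](O)(C(C)C(=O)OC)[C@H](OC(C)=O)[C@@H]3[C@]2(C)C=C[C@@H](OC(C)=O)[C@@]3(C)O | intermediate
30 | bicyclo[8.4.0] 2,7-diketone: 5(16)-methylene, 9,12-diacetate, 8,11-diol, methyl ester on C-17 (C-17 mixture) | C=C1CCC(=O)[C@@]2(C)C=C[C@@H](OC(C)=O)[C@@](C)(O)[C@@H]2[C@@H](OC(C)=O)[C@](O)(C(C)C(=O)OC)C(=O)C1 | intermediate
31 | (6S)-6-chloro derivative of 30 | C=C1CCC(=O)[C@@]2(C)C=C[C@@H](OC(C)=O)[C@@](C)(O)[C@@H]2[C@@H](OC(C)=O)[C@](O)(C(C)C(=O)OC)C(=O)[C@H]1Cl | intermediate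
32 | (2R,6S,7R)-6-chloro-2,7-diol methyl ester | C=C1CC[C@@H](O)[C@@]2(C)C=C[C@@H](OC(C)=O)[C@@](C)(O)[C@@H]2[C@@H](OC(C)=O)[C@](O)(C(C)C(=O)OC)[C@@H](O)[C@H]1Cl | intermediate (not isolated)
33 | 2-hydroxy-9,12-diacetoxy-6-chloro-8,11-dihydroxy 19,7-lactone (C-17 mixture) | C=C1CC[C@@H](O)[C@@]2(C)C=C[C@@H](OC(C)=O)[C@@](C)(O)[C@@H]2[C@@H](OC(C)=O)[C@]2(O)C(C)C(=O)O[C@H]2[C@H]1Cl | intermediate
34 | (17R) epimer of 33 | C=C1CC[C@@H](O)[C@@]2(C)C=C[C@@H](OC(C)=O)[C@@](C)(O)[C@@H]2[C@@H](OC(C)=O)[C@]2(O)[C@@H](C)C(=O)O[C@H]2[C@H]1Cl | intermediate (not isolated)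
35 | CNP0259091.2: (1S,2R,6S,7R,8R,9R,10S,11S,12R,17R)-2,9,12-triacetoxy-6-chloro-8,11-dihydroxy-5(16),13-diene 19,7-lactone | C=C1CC[C@@H](OC(C)=O)[C@@]2(C)C=C[C@@H](OC(C)=O)[C@@](C)(O)[C@@H]2[C@@H](OC(C)=O)[C@]2(O)[C@@H](C)C(=O)O[C@H]2[C@H]1Cl | target

## Step count and weak points

Total step count: 17. Longest linear sequence: 17 (the route is fully linear from 1).

The three steps most likely to fail:

**Step 14 (ozonolysis).** Ozone may not discriminate the hindered ring-fusion olefin from the exocyclic methylene. The fallback carries the methylene in latent form and sets out from 28. Addition of Me3SiCH2Li in the presence of CeCl3 (THF, −78 °C) to the C-5 ketone gives the C-5 β-hydroxysilane F1, in which the ring-fusion olefin is the only electron-rich double bond. Ozonolysis with Me2S work-up then gives the β-hydroxysilane diketone F2. Peterson elimination with HF·pyridine in MeCN at 0 °C unveils the methylene, and the route is rejoined at 30.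

**Step 15 (C-6 chlorination).** The dienolate may be attacked at C-16 instead of C-6, or from the wrong face to give the 6R chloride. The fallback replaces electrophilic chlorine by oxygenation and displacement and sets out from 30. The same lithium dienolate is trapped with Me3SiCl as the C-7 silyl dienol ether F3. Dimethyldioxirane epoxidises its electron-rich enol ether double bond (Rubottom, regiochemically unambiguous) to give the 6-hydroxy ketone F4, expected as the 6R alcohol if the reagent again prefers that face. An Appel reaction (PPh3, CCl4, CH2Cl2, 0 °C) displaces the activated α-keto allylic alcohol with inversion, and the route is rejoined at 31. This fallback corrects the wrong-face outcome; it does not help if the face is right and only the C-6/C-16 regiochemistry is wrong.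

**Step 16 (double reduction).** Substrate control may give the wrong configuration at C-7 (the Cornforth preference opposes the chelate) or at C-2. The fallback uses reagent control in two separate reductions and sets out from 31. (R)-2-methyl-CBS-oxazaborolidine with catecholborane (toluene, −78 °C) reduces only the activated α-chloro ketone at C-7, and the alkoxide lactonises (PPTS) to the 2-keto chlorolactone F5. (S)-2-methyl-CBS-oxazaborolidine with catecholborane then reduces the C-2 ketone, treating the quaternary C-1 as the large group, and the route is rejoined at 33.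

## Further compounds

F1 | step 14 | C-5 (trimethylsilyl)methyl carbinol derived from 28 (C-5 epimers, C-17 mixture) | C[Si](C)(C)CC1(O)CCC2=C(C1)[C@@](O)(C(C)C(=O)OC)[C@H](OC(C)=O)[C@@H]3[C@]2(C)C=C[C@@H](OC(C)=O)[C@@]3(C)O
F2 | step 14 | ten-membered 2,7-diketone carrying the C-5 β-hydroxysilane | C[Si](C)(C)CC1(O)CCC(=O)[C@@]2(C)C=C[C@@H](OC(C)=O)[C@@](C)(O)[C@@H]2[C@@H](OC(C)=O)[C@](O)(C(C)C(=O)OC)C(=O)C1
F3 | step 15 | C-7 trimethylsilyl dienol ether of 30 (C-6=C-7, C-5=C-16) | C=C1CCC(=O)[C@@]2(C)C=C[C@@H](OC(C)=O)[C@@](C)(O)[C@@H]2[C@@H](OC(C)=O)[C@](O)(C(C)C(=O)OC)C(O[Si](C)(C)C)=C1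
F4 | step 15 | (6R)-6-hydroxy 2,7-diketone | C=C1CCC(=O)[C@@]2(C)C=C[C@@H](OC(C)=O)[C@@](C)(O)[C@@H]2[C@@H](OC(C)=O)[C@](O)(C(C)C(=O)OC)C(=O)[C@@H]1O
F5 | step 16 | 2-keto (6S,7R)-chlorolactone (C-17 mixture) | C=C1CCC(=O)[C@@]2(C)C=C[C@@H](OC(C)=O)[C@@](C)(O)[C@@H]2[C@@H](OC(C)=O)[C@]2(O)C(C)C(=O)O[C@H]2[C@H]1Cl
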